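**Retrosynthetic overview**

- The strategy rests on the six-membered quinone ring: C1 and C4 carbonyls, C2 hydroxyl, C3 henicosyl, C5 methoxyl, C6 hydrogen. This is a 1,2,4,5-tetraoxygenated benzene at a higher oxidation level. The C2 hydroxyl is traced back to a C–B bond and the C1/C4 carbonyl pair to a 4-methoxyphenol.
- That benzene ring, the only ring, is cut at C4–C3, C2–C1 and C1–C6 by a chromium carbene benzannulation. C4 is the carbene carbon, C1 a carbonyl ligand, C2–C3 the alkyne of a henicosyl alkynylboronate, and C5–C6 a 1-methoxyvinyl group.
- The carbene complex comes from methyl vinyl ether and chromium hexacarbonyl. The alkynylboronate comes from 1-bromohenicosane, lithium acetylide and an isopropoxy pinacol borate.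
- Order: the ring is closed in step 4; Ce(IV) then turns C1/C4 into the quinone, and an amine N-oxide turns C2–B into C2–OH.

Key step: step 4

Assumption: the target has no stereogenic element (planar quinone, unbranched chain), so the single enantiomer asked for is the compound itself; 1-bromohenicosane is taken as a catalogue compound.

**Route**

Step 1
Reactants: 1 methyl vinyl ether; 2 chromium hexacarbonyl
Product: 5 pentacarbonyl[methoxy(1-methoxyvinyl)carbene]chromium(0), via (1-methoxyvinyl)lithium 3 (not isolated), via lithium acylchromate 4 (not isolated)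
Conditions: 1 (excess, condensed), t-BuLi, THF, −78 → 0 °C; added to Cr(CO)6, Et2O, 0 °C → rt; solvent removed; Me3OBF4, CH2Cl2, 0 °C; short silica plug (pentane) under Ar, used at once
Reagents that add atoms: trimethyloxonium tetrafluoroborate, C[O+](C)C.F[B-](F)(F)F
Why: Fischer carbene synthesis, in which the ether oxygen acidifies the α-vinyl C–H for lithiation, the vinyllithium adds to a carbonyl ligand to give the acylchromate, and the hard oxonium salt methylates the acyl oxygen; the α-methoxyl occupies the position that the methyl group holds in the well-behaved isopropenyl complexes.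

Step 2
Reactants: 6 1-bromohenicosane; 7 lithium acetylide–ethylenediamine complex
Product: 8 tricos-1-yne
Conditions: DMSO/THF, 10 °C → rt, Ar
Reagents that add atoms: none
Why: SN2 alkylation of an acetylide by an unhindered primary bromide in a dipolar aprotic medium, with THF keeping the waxy C21 bromide in solution and the complexed monolithium acetylide limiting the reaction to mono-alkylation.

Step 3
Reactants: 8 tricos-1-yne; 9 2-isopropoxy-4,4,5,5-tetramethyl-1,3,2-dioxaborolane
Product: 12 4,4,5,5-tetramethyl-2-(tricos-1-yn-1-yl)-1,3,2-dioxaborolane, via lithium tricos-1-yn-1-ide 10 (not isolated), via lithium alkynyl(isopropoxy)borate 11 (not isolated)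
Conditions: n-BuLi, THF, −20 °C; 9, −78 °C; HCl·Et2O, −78 °C → rt; LiCl filtered off, product crystallised from cold pentane
Reagents that add atoms: none
Why: Borylation of a lithium acetylide with an alkoxyborolane followed by anhydrous acid (Brown-type alkynylboronate synthesis), in which HCl strips isopropoxide from the ate complex as isopropanol and the absence of water protects the base-labile alkynyl C–B bond.

Step 4
Reactants: 5 pentacarbonyl[methoxy(1-methoxyvinyl)carbene]chromium(0); 12 4,4,5,5-tetramethyl-2-(tricos-1-yn-1-yl)-1,3,2-dioxaborolane
Product: 14 3-henicosyl-4,5-dimethoxy-2-(4,4,5,5-tetramethyl-1,3,2-dioxaborolan-2-yl)phenol, via tricarbonyl(η6-arene)chromium complex 13 (not isolated)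
Conditions: 5 (1.0 equiv), 12 (1.3 equiv), THF (0.05 M), 45 °C, Ar, 14 h; then air, rt; chromatography on silica
Reagents that add atoms: none
Why: Dötz benzannulation: thermal loss of a cis carbonyl from 5 lets the alkyne of 12 coordinate and insert into the Cr=C bond (C4–C3) to give an η1,η3-vinylcarbene, CO insertion then gives the η4-dienylketene (C2–C1), and 6π electrocyclisation onto the methylene terminus followed by enolisation closes the benzene ring at C1–C6. The one ring is thus formed by electrocyclic closure of a metal-bound dienylketene and no stereocentre is created. The closest known reaction type is the chromium carbene benzannulation of 1-alkynyl pinacol boronates with aryl and alkenyl methoxycarbene complexes to give ortho-boryl 4-methoxyphenols, and cyclic α-alkoxyalkenyl carbene complexes are established partners in the same annulation. The step needs one orientation of insertion, with the boron-bearing alkyne carbon ending next to the CO-derived C1 and the chain-bearing carbon bonded to the carbene carbon C4. This is the orientation documented for alkynyl pinacol boronates and also the sterically normal one, since the bulky boronate sits on the alkyne carbon remote from the carbene carbon while the unbranched chain is tolerated beside C4. The free methylene terminus of the 1-methoxyvinyl group is the only carbon available for ring closure, so the second methoxyl comes out at C5 and the carbene methoxyl para to the new phenol; the tricarbonylchromium fragment of 13 is shed on exposure to air.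

Step 5
Reactants: 14 3-henicosyl-4,5-dimethoxy-2-(4,4,5,5-tetramethyl-1,3,2-dioxaborolan-2-yl)phenol
Product: 15 3-henicosyl-5-methoxy-2-(4,4,5,5-tetramethyl-1,3,2-dioxaborolan-2-yl)cyclohexa-2,5-diene-1,4-dione
Conditions: CAN (2.5 equiv), MeCN/THF/H2O, 0 °C, 15 min
Reagents that add atoms: water, O
Why: Oxidative demethylation of a 4-methoxyphenol by Ce(IV), in which two-electron oxidation gives the C4 oxocarbenium ion, water adds at C4 and methanol leaves; only the C1 hydroxyl/C4 methoxyl pair is para-related, so the C5 methoxyl remains, and the pinacol boronate is expected to tolerate the short cold exposure as in known conversions of ortho-boryl 4-methoxyphenols into quinone boronates.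

Step 6
Reactants: 15 3-henicosyl-5-methoxy-2-(4,4,5,5-tetramethyl-1,3,2-dioxaborolan-2-yl)cyclohexa-2,5-diene-1,4-dione
Product: 17 3-henicosyl-2-hydroxy-5-methoxycyclohexa-2,5-diene-1,4-dione (the target), via quinonyl pinacol borate 16 (not isolated)
Conditions: Me3NO (anhydrous, 2 equiv), CH2Cl2, 0 °C → rt; then 1 M HCl work-up
Reagents that add atoms: trimethylamine N-oxide, C[N+](C)(C)[O-]
Why: Amine N-oxide oxidation of an sp2 C–B bond, in which the oxide adds to boron, C2 migrates from boron to oxygen with loss of trimethylamine to give borate 16, and dilute acid hydrolyses the B–O bond to the C2 hydroxyl; a non-peroxidic oxidant is chosen so that the quinone C=C bonds and the C5 vinylogous ester are not attacked.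

**Compound list**

1 | methyl vinyl ether | COC=C | starting material
2 | chromium hexacarbonyl | O=C=[Cr](=C=O)(=C=O)(=C=O)(=C=O)=C=O | starting material
3 | (1-methoxyvinyl)lithium | [Li]C(=C)OC | intermediate
4 | lithium pentacarbonyl[(1-methoxyvinyl)(oxido)carbene]chromate (lithium acylchromate) | [Li+].[O-]C(C(OC)=C)=[Cr](=C=O)(=C=O)(=C=O)(=C=O)=C=O | intermediate
5 | pentacarbonyl[methoxy(1-methoxyvinyl)carbene]chromium(0) | COC(C(OC)=C)=[Cr](=C=O)(=C=O)(=C=O)(=C=O)=C=O | intermediate
6 | 1-bromohenicosane | CCCCCCCCCCCCCCCCCCCCCBr | starting material
7 | lithium acetylide–ethylenediamine complex | [Li]C#C.NCCN | starting material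
8 | tricos-1-yne | CCCCCCCCCCCCCCCCCCCCCC#C | intermediate
9 | 2-isopropoxy-4,4,5,5-tetramethyl-1,3,2-dioxaborolane | CC(C)OB1OC(C)(C)C(C)(C)O1 | starting material
10 | lithium tricos-1-yn-1-ide | CCCCCCCCCCCCCCCCCCCCCC#C[Li] | intermediate
11 | lithium isopropoxy(pinacolato)(tricos-1-yn-1-yl)borate | [Li+].CCCCCCCCCCCCCCCCCCCCCC#C[B-]1(OC(C)C)OC(C)(C)C(C)(C)O1 | intermediate
12 | 4,4,5,5-tetramethyl-2-(tricos-1-yn-1-yl)-1,3,2-dioxaborolane | CCCCCCCCCCCCCCCCCCCCCC#CB1OC(C)(C)C(C)(C)O1 | intermediate
13 | tricarbonyl[η6-3-henicosyl-4,5-dimethoxy-2-(4,4,5,5-tetramethyl-1,3,2-dioxaborolan-2-yl)phenol]chromium(0) (π-bonding not encoded in the SMILES) | CCCCCCCCCCCCCCCCCCCCCc1c(B2OC(C)(C)C(C)(C)O2)c(O)cc(OC)c1OC.O=C=[Cr](=C=O)=C=O | intermediate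
14 | 3-henicosyl-4,5-dimethoxy-2-(4,4,5,5-tetramethyl-1,3,2-dioxaborolan-2-yl)phenol | CCCCCCCCCCCCCCCCCCCCCc1c(B2OC(C)(C)C(C)(C)O2)c(O)cc(OC)c1OC | intermediate
15 | 3-henicosyl-5-methoxy-2-(4,4,5,5-tetramethyl-1,3,2-dioxaborolan-2-yl)cyclohexa-2,5-diene-1,4-dione | CCCCCCCCCCCCCCCCCCCCCC1=C(B2OC(C)(C)C(C)(C)O2)C(=O)C=C(OC)C1=O | intermediate
16 | 3-henicosyl-5-methoxy-2-[(4,4,5,5-tetramethyl-1,3,2-dioxaborolan-2-yl)oxy]cyclohexa-2,5-diene-1,4-dione | CCCCCCCCCCCCCCCCCCCCCC1=C(OB2OC(C)(C)C(C)(C)O2)C(=O)C=C(OC)C1=O | intermediate
17 | 3-henicosyl-2-hydroxy-5-methoxycyclohexa-2,5-diene-1,4-dione (CNP0317656.0) | CCCCCCCCCCCCCCCCCCCCCC1=C(O)C(=O)C=C(OC)C1=O | target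

**Step count**

Total steps: 6. Longest linear sequence: 5 steps (6 → 8 → 12 → 14 → 15 → 17).

**Steps most likely to fail**

Step 4. The alkyne may insert in the opposite or a mixed orientation, which would put the chain beside the CO-derived carbon and lead to the 6-methoxy isomer of the quinone. The carbene complex may also oligomerise through its unsubstituted methylene before it captures the alkyne, or the ring may close without CO insertion. The fallback is a metal-free route that sets out from 6 and comes back at 17. Oxidation of 6 with anhydrous trimethylamine N-oxide in DMSO (Ganem variant of the Kornblum oxidation) should give henicosanal F1. Three-component reductive alkylation of commercial 2,5-dihydroxy-1,4-benzoquinone with F1 and Hantzsch ester under proline catalysis (Knoevenagel condensation, then conjugate hydride transfer to the quinone methide) should give 3-henicosyl-2,5-dihydroxycyclohexa-2,5-diene-1,4-dione F2. Acid-catalysed methanolysis (MeOH, cat. H2SO4, reflux) is expected to etherify the vinylogous acid at the less hindered oxygen remote from the chain, which gives 17.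

Step 6. The N-oxide or the liberated amine may attack the electron-poor quinone instead of boron, or the C–B bond may be lost by protodeboronation in place of the 1,2-shift. The fallback sets out from 15 and comes back at 17. Reduction with aqueous sodium dithionite (EtOAc/H2O) should give 3-henicosyl-5-methoxy-2-(4,4,5,5-tetramethyl-1,3,2-dioxaborolan-2-yl)benzene-1,4-diol F3. Its now electron-rich aryl C–B bond is oxidised with H2O2/NaHCO3 in degassed THF/H2O to 3-henicosyl-5-methoxybenzene-1,2,4-triol F4. Admission of air to the same flask oxidises the hydroxyhydroquinone to 17; the C5 methoxyl fixes which oxygens become the carbonyls.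

Step 1. The neutral carbene complex may decompose or oligomerise on silica or on concentration, and methylation may stall in the presence of lithium salts. The fallback sets out from 4 and comes back at 5. Salt metathesis of crude 4 with tetramethylammonium bromide in degassed water should precipitate tetramethylammonium pentacarbonyl[(1-methoxyvinyl)(oxido)carbene]chromate F5, a solid that can be purified and stored. F5 is methylated with methyl triflate in CH2Cl2 at −20 → 0 °C immediately before the annulation and filtered under argon. The resulting solution of 5 is carried into step 4 without chromatography, so the sensitive complex is never isolated.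

**Further compounds**

F1 | step 4 | henicosanal | CCCCCCCCCCCCCCCCCCCCC=O
F2 | step 4 | 3-henicosyl-2,5-dihydroxycyclohexa-2,5-diene-1,4-dione | CCCCCCCCCCCCCCCCCCCCCC1=C(O)C(=O)C=C(O)C1=O
F3 | step 6 | 3-henicosyl-5-methoxy-2-(4,4,5,5-tetramethyl-1,3,2-dioxaborolan-2-yl)benzene-1,4-diol | CCCCCCCCCCCCCCCCCCCCCc1c(B2OC(C)(C)C(C)(C)O2)c(O)cc(OC)c1O
F4 | step 6 | 3-henicosyl-5-methoxybenzene-1,2,4-triol | CCCCCCCCCCCCCCCCCCCCCc1c(O)c(O)cc(OC)c1O
F5 | step 1 | tetramethylammonium pentacarbonyl[(1-methoxyvinyl)(oxido)carbene]chromate | C[N+](C)(C)C.[O-]C(C(OC)=C)=[Cr](=C=O)(=C=O)(=C=O)(=C=O)=C=O
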